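The target is a benzo-fused 2-oxabicyclo[2.2.2]octane: bridgeheads C7 and C10 (abietane numbering) are spanned by the catechol carbons C8–C9, by C6–C5 and by O–C20. C8 lies para to the C12 hydroxyl and C9 ortho to the C11 hydroxyl, so free 3-isopropylcatechol can serve twice as a carbon nucleophile. The route rests on one acid-triggered double Friedel–Crafts annulation of this catechol with a ring A dihydropyran that carries an allylic acetal at C7 and a tertiary allylic alcohol at C10. It forms C7–C8 and C9–C10, both bridged rings, and relays the catalysis-set C2 acetoxy center to C7 and C10; hydrogenation of C5=C6 then sets C5.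

Key step: step 7

Remark: abietane numbering is used for the skeleton (ring A = C1–C5, C10; ring B = C5–C10; aromatic ring C = C8, C9, C11–C14; C20 = the OCH2 bridge carbon). Anhydrous 2 is assumed to be obtained by drying and distilling the commercial aqueous solution.

**Step 1**
Reactants: 1 5,5-dimethylcyclohex-2-en-1-one; 2 2,2-dimethoxyacetaldehyde
Product: 3 6-(1-hydroxy-2,2-dimethoxyethyl)-5,5-dimethylcyclohex-2-en-1-one (racemic diastereomer mixture)
Conditions: LiN(iPr)2 (commercial solution, 1.1 equiv), THF, −78 °C; then 2, −78 °C; aq. NH4Cl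
Reagents that add atoms: none
Why: Kinetic deprotonation of the enone by the lithium amide occurs only at the alpha-prime methylene next to the gem-dimethyl carbon, and the lithium enolate adds to the aldehyde in a directed aldol reaction whose two new centers are removed in step 2.

**Step 2**
Reactants: 3 6-(1-hydroxy-2,2-dimethoxyethyl)-5,5-dimethylcyclohex-2-en-1-one
Product: 5 (Z)-6-(2,2-dimethoxyethylidene)-5,5-dimethylcyclohex-2-en-1-one, via mesylate 4 (not isolated)
Conditions: MsCl, Et3N, CH2Cl2, 0 °C; then DBU, rt
Reagents that add atoms: methanesulfonyl chloride, CS(=O)(=O)Cl (its atoms stay only in 4)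
Why: Mesylation and E1cB elimination (aldol condensation) should give the exocyclic enone with the acetal carbon cis to the carbonyl carbon, because the other geometry suffers allylic strain with the gem-dimethyl group.

**Step 3**
Reactants: 5 (Z)-6-(2,2-dimethoxyethylidene)-5,5-dimethylcyclohex-2-en-1-one
Product: 7 (S,Z)-2-(2,2-dimethoxyethylidene)-5-hydroxy-3,3-dimethylcyclohexan-1-one, via boronate 6 (not isolated)
Conditions: CuCl (5 mol %), NaOtBu (10 mol %), (R)-1-[(Sp)-2-(diphenylphosphino)ferrocenyl]ethyldicyclohexylphosphine (Josiphos, 6 mol %), B2pin2, MeOH (2 equiv), THF, rt; then NaBO3·4H2O, THF–H2O, 0 °C to rt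
Reagents that add atoms: bis(pinacolato)diboron, CC1(C)OB(OC1(C)C)B1OC(C)(C)C(C)(C)O1 (boron of 6 only); sodium perborate, [Na+].[O-]OB=O (hydroxyl oxygen of 7)
Why: Copper-catalysed enantioselective conjugate borylation should attack the unhindered ring enone CH rather than the trisubstituted exocyclic acceptor, the chiral Josiphos–copper boryl complex (ligand enantiomer to be chosen for the S product) sets the C–B center, and perborate oxidation converts C–B to C–OH with retention.

**Step 4**
Reactants: 7 (S,Z)-2-(2,2-dimethoxyethylidene)-5-hydroxy-3,3-dimethylcyclohexan-1-one; 8 (chloromethyl)(isopropoxy)dimethylsilane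
Product: 10 (5S,Z)-2-(2,2-dimethoxyethylidene)-1-(hydroxymethyl)-3,3-dimethylcyclohexane-1,5-diol (both C1 epimers), via silyl carbinol 9 (not isolated)
Conditions: 8 (3.5 equiv), Mg, THF, rt (Grignard formation); 7, 0 °C to rt; aq. NH4Cl; then KF, KHCO3, 30% H2O2, THF–MeOH, rt
Reagents that add atoms: hydrogen peroxide, OO (oxygen of the CH2OH group)
Why: The Grignard reagent made from 8 (Tamao's hydroxymethyl anion equivalent) adds 1,2 to the ketone after deprotonating the free hydroxyl, and Tamao oxidation replaces silicon by hydroxyl; the configuration of the new carbinol center is immaterial because it is ionised in step 7.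

**Step 5**
Reactants: 10 (5S,Z)-2-(2,2-dimethoxyethylidene)-1-(hydroxymethyl)-3,3-dimethylcyclohexane-1,5-diol
Product: 11 (7S)-3-methoxy-5,5-dimethyl-3,5,6,7,8,8a-hexahydro-1H-isochromene-7,8a-diol (mixture at C3 and C8a; isochromene C7 = abietane C2)
Conditions: PPTS (10 mol %), MeOH, rt
Reagents that add atoms: none
Why: Acid-catalysed intramolecular transacetalisation through the allylic oxocarbenium ion should close the six-membered ring with the primary hydroxyl (6-exo) under the thermodynamic control known from Fischer glycosidation, the acetal center forming as an inconsequential anomeric mixture.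

**Step 6**
Reactants: 11 (7S)-3-methoxy-5,5-dimethyl-3,5,6,7,8,8a-hexahydro-1H-isochromene-7,8a-diol
Product: 12 (7S)-8a-hydroxy-3-methoxy-5,5-dimethyl-3,5,6,7,8,8a-hexahydro-1H-isochromen-7-yl acetate
Conditions: Ac2O (1.2 equiv), pyridine, DMAP (5 mol %), CH2Cl2, 0 °C
Reagents that add atoms: acetic anhydride, CC(=O)OC(C)=O
Why: DMAP-catalysed acylation should esterify the secondary alcohol only, since the tertiary allylic alcohol is too hindered to react at 0 °C, and the carbinol configuration is untouched.

**Step 7**
Reactants: 12 (7S)-8a-hydroxy-3-methoxy-5,5-dimethyl-3,5,6,7,8,8a-hexahydro-1H-isochromen-7-yl acetate; 13 3-isopropylcatechol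
Product: 15 (2S,7S,10R)-2-acetoxy-7,20-epoxyabieta-5,8,11,13-tetraene-11,12-diol, via C-aryl dihydropyran 14 (not isolated)
Conditions: 13 (1.5 equiv), TfOH (10 mol %), CH2Cl2–(CF3)2CHOH (9:1), argon, −40 °C, then 0 °C
Reagents that add atoms: none
Why: TfOH ionises the allylic acetal of 12 to an oxocarbenium ion, which alkylates 13 at C8, the unhindered position para to the C12 hydroxyl, to give 14; the tertiary allylic alcohol of 14 then ionises to an allyl cation that the neighbouring arene carbon C9 (ortho to the C11 hydroxyl, preferred over C14, which is flanked by the isopropyl group) captures at C10. The closest known reaction types are the Ferrier-type aryl C-glycosylation of 2-alkoxydihydropyrans and the dehydrative Friedel–Crafts allylation with tertiary allylic alcohols, the bridging closure resembling the Grewe cyclisation. The C9–C10 bond closes ring B (6-endo with respect to the allyl cation) and the isochroman ring (6-exo) at once, across the boat form of the dihydropyran. C10 is controlled by C2: with the acetoxy group equatorial on the ring A half-chair, C9 enters on the face opposite the pseudoaxial C4 methyl and C20 becomes axial and trans to the acetoxy group, whereas the other face would place aryl or acetoxy syn-axial to that methyl. C7 is tied to C10 because only the cis-1,4 arrangement can bridge, and the wrong C7 epimer of 14 should be corrected by reversible ionisation of its benzylic, allylic C–O bond. The step needs the acetal to ionise before the tertiary alcohol and carbon attack at C8 before C9, which the low-temperature stage and the C12 hydroxyl (both its ortho positions are substituted, so it can direct only para) should secure.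

**Step 8**
Reactants: 15 (2S,7S,10R)-2-acetoxy-7,20-epoxyabieta-5,8,11,13-tetraene-11,12-diol
Product: 16 (2S,5S,7S,10R)-2-acetoxy-7,20-epoxyabieta-8,11,13-triene-11,12-diol (2α-acetoxy-20-deoxocarnosol)
Conditions: H2 (3 atm), PtO2 (10 mol %), EtOAc, rt
Reagents that add atoms: none
Why: Heterogeneous syn-hydrogenation of the strained bicyclo[2.2.2]octene double bond over PtO2 (chosen over palladium to spare the allylic, benzylic C7–O bond) should deliver hydrogen to the face syn to the flat benzo bridge and anti to the C20 methylene and the pseudoaxial C4 methyl, which places H5 trans to C20.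

**Compound list**
1 | 5,5-dimethylcyclohex-2-en-1-one | O=C1C=CCC(C)(C)C1 | starting material
2 | 2,2-dimethoxyacetaldehyde | COC(OC)C=O | starting material
3 | 6-(1-hydroxy-2,2-dimethoxyethyl)-5,5-dimethylcyclohex-2-en-1-one (racemic diastereomer mixture) | O=C1C=CCC(C)(C)C1C(O)C(OC)OC | intermediate
4 | 1-(6,6-dimethyl-2-oxocyclohex-3-en-1-yl)-2,2-dimethoxyethyl methanesulfonate | O=C1C=CCC(C)(C)C1C(OS(C)(=O)=O)C(OC)OC | intermediate (not isolated)
5 | (Z)-6-(2,2-dimethoxyethylidene)-5,5-dimethylcyclohex-2-en-1-one | O=C1C=CCC(C)(C)/C1=C/C(OC)OC | intermediate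
6 | (S,Z)-2-(2,2-dimethoxyethylidene)-3,3-dimethyl-5-(4,4,5,5-tetramethyl-1,3,2-dioxaborolan-2-yl)cyclohexan-1-one | CC1(C)OB(OC1(C)C)[C@H]1CC(C)(C)/C(=C/C(OC)OC)C(=O)C1 | intermediate (not isolated)
7 | (S,Z)-2-(2,2-dimethoxyethylidene)-5-hydroxy-3,3-dimethylcyclohexan-1-one | O[C@H]1CC(C)(C)/C(=C/C(OC)OC)C(=O)C1 | intermediate
8 | (chloromethyl)(isopropoxy)dimethylsilane | CC(C)O[Si](C)(C)CCl | starting material
9 | (5S,Z)-2-(2,2-dimethoxyethylidene)-1-{[isopropoxy(dimethyl)silyl]methyl}-3,3-dimethylcyclohexane-1,5-diol (both C1 epimers) | O[C@H]1CC(C)(C)/C(=C/C(OC)OC)C(O)(C[Si](C)(C)OC(C)C)C1 | intermediate (not isolated)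
10 | (5S,Z)-2-(2,2-dimethoxyethylidene)-1-(hydroxymethyl)-3,3-dimethylcyclohexane-1,5-diol (both C1 epimers) | O[C@H]1CC(C)(C)/C(=C/C(OC)OC)C(O)(CO)C1 | intermediate
11 | (7S)-3-methoxy-5,5-dimethyl-3,5,6,7,8,8a-hexahydro-1H-isochromene-7,8a-diol (mixture at C3 and C8a) | O[C@H]1CC(C)(C)C2=CC(OC)OCC2(O)C1 | intermediate
12 | (7S)-8a-hydroxy-3-methoxy-5,5-dimethyl-3,5,6,7,8,8a-hexahydro-1H-isochromen-7-yl acetate (mixture at C3 and C8a) | CC(=O)O[C@H]1CC(C)(C)C2=CC(OC)OCC2(O)C1 | intermediate
13 | 3-isopropylcatechol (3-(propan-2-yl)benzene-1,2-diol) | CC(C)c1cccc(O)c1O | starting material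
14 | (7S)-3-(3,4-dihydroxy-5-isopropylphenyl)-8a-hydroxy-5,5-dimethyl-3,5,6,7,8,8a-hexahydro-1H-isochromen-7-yl acetate (mixture at C3 and C8a) | CC(=O)O[C@H]1CC(C)(C)C2=CC(OCC2(O)C1)c1cc(O)c(O)c(C(C)C)c1 | intermediate (not isolated)
15 | (2S,7S,10R)-2-acetoxy-7,20-epoxyabieta-5,8,11,13-tetraene-11,12-diol | CC(=O)O[C@H]1CC(C)(C)C2=C[C@@H]3OC[C@@]2(C1)c1c3cc(C(C)C)c(O)c1O | intermediate
16 | (2S,5S,7S,10R)-2-acetoxy-7,20-epoxyabieta-8,11,13-triene-11,12-diol | CC(=O)O[C@H]1CC(C)(C)[C@@H]2C[C@@H]3OC[C@@]2(C1)c1c3cc(C(C)C)c(O)c1O | target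

Total step count: 8. Longest linear sequence: 8 steps (from 1).

**Steps most likely to fail**

Step 7. The free catechol may be alkylated on oxygen and the group may then migrate to C9, or the C10 cation may lose a proton instead of being captured; either process erodes site selectivity. The fallback sets out from 13 and 12 and comes back at 16. Compound 13 is benzylated (BnBr, K2CO3, DMF) to 1,2-bis(benzyloxy)-3-isopropylbenzene F1. F1 and 12 are annulated with BF3·OEt2 in CH2Cl2 (−78 to 0 °C), where only carbon attack para to the C12 ether oxygen is open, to give the dibenzyl ether of 15, (2S,7S,10R)-2-acetoxy-11,12-bis(benzyloxy)-7,20-epoxyabieta-5,8,11,13-tetraene F2. Hydrogen with palladium on carbon (Pd/C) in EtOAc then cleaves both benzyl ethers and saturates C5=C6, giving 16.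

Step 8. Hydrogen may be delivered to the wrong face of C5=C6, or the allylic, benzylic C7–O bond may undergo hydrogenolysis. The fallback sets out from 15 and comes back at 16. Compound 15 is peracetylated (Ac2O, pyridine) to the triacetate (2S,7S,10R)-2,11,12-triacetoxy-7,20-epoxyabieta-5,8,11,13-tetraene F3. Radical hydrogen-atom-transfer hydrogenation (Mn(dpm)3 with dpm = dipivaloylmethanate, PhSiH3, tBuOOH, iPrOH, rt) should give (2S,5S,7S,10R)-2,11,12-triacetoxy-7,20-epoxyabieta-8,11,13-triene F4, because the tertiary C5 radical takes up hydrogen under thermodynamic control to the trans A/B fusion. Hydrazine hydrate in THF at 0 °C then cleaves the two aryl acetates and leaves the alkyl acetate, giving 16.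

Step 3. Borylation may occur at the exocyclic acceptor, or the facial discrimination by the copper catalyst may be poor. The fallback sets out from 5 and comes back at 7. Amine-catalysed asymmetric nucleophilic epoxidation of the ring enone (30% H2O2, 9-amino-9-deoxy-epi-quinine bis(trifluoroacetate), dioxane) gives the epoxy ketone (1S,6S,Z)-3-(2,2-dimethoxyethylidene)-4,4-dimethyl-7-oxabicyclo[4.1.0]heptan-2-one F5. Reductive opening of the epoxide at the alpha carbon with NaBH4, (PhSe)2 and AcOH in EtOH then gives 7.

**Further compounds**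
F1 | step 7 | 1,2-bis(benzyloxy)-3-isopropylbenzene | CC(C)c1cccc(OCc2ccccc2)c1OCc1ccccc1
F2 | step 7 | (2S,7S,10R)-2-acetoxy-11,12-bis(benzyloxy)-7,20-epoxyabieta-5,8,11,13-tetraene | CC(=O)O[C@H]1CC(C)(C)C2=C[C@@H]3OC[C@@]2(C1)c1c3cc(C(C)C)c(OCc2ccccc2)c1OCc1ccccc1
F3 | step 8 | (2S,7S,10R)-2,11,12-triacetoxy-7,20-epoxyabieta-5,8,11,13-tetraene | CC(=O)O[C@H]1CC(C)(C)C2=C[C@@H]3OC[C@@]2(C1)c1c3cc(C(C)C)c(OC(C)=O)c1OC(C)=O
F4 | step 8 | (2S,5S,7S,10R)-2,11,12-triacetoxy-7,20-epoxyabieta-8,11,13-triene | CC(=O)O[C@H]1CC(C)(C)[C@@H]2C[C@@H]3OC[C@@]2(C1)c1c3cc(C(C)C)c(OC(C)=O)c1OC(C)=O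
F5 | step 3 | (1S,6S,Z)-3-(2,2-dimethoxyethylidene)-4,4-dimethyl-7-oxabicyclo[4.1.0]heptan-2-one | O1[C@H]2CC(C)(C)/C(=C/C(OC)OC)C(=O)[C@@H]12
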